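**Plan**
- **Cuts:** The C4 ketone of ring C is read as its silyl enol ether, so C3–C4 becomes a C=C bond, which is cut first (retro-metathesis). The next cuts are O1–C2 (allylic etherification), the side-chain C=C (olefination), and the furan O–C2' and C3'–alkyne bonds (coupling–annulation).
- **Enabling feature:** C4 sits on C4a and O1 on the adjacent C8a of ring A, and C3 is bonded to C2. An acetyl group on C4a and a vinyl group on C2 therefore form a 1,7-diene clamped by the ortho-disubstituted ring A, and ring C is a masked 4-silyloxy-2H-chromene.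
- **Forward order:** The furan ring of the benzofuran is made first (step 1), followed by the three-carbon chain (steps 2–4). Ring A is joined through O1–C2 (step 5) and the ketone is enol-silylated (step 6). Ring C closes last (step 7) and the ketone is unmasked (step 8).
- **Stereochemistry:** The only stereocentre, (S)-C2, is set by the chiral phosphoramidite ligand in the iridium-catalysed branched-selective etherification. Later steps avoid phenoxide, enolate, free Lewis acid, heat and light.

Key step: step 7

Assumption: the sense of induction in step 5 is taken by analogy with cinnamyl carbonates and aryloxides, for which the (Sa,Sc,Sc)-ligand is expected to give the (S)-ether; both ligand antipodes are commercial, so a reversed sense would only call for the mirror-image ligand.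

**Step 1**
Reactants: 1 4-hydroxy-3-iodobenzaldehyde; 2 4-ethynylanisole
Product: 4 2-(4-methoxyphenyl)-1-benzofuran-5-carbaldehyde, via o-alkynylphenol 3 (not isolated)
Conditions: PdCl2(PPh3)2 (2 mol %), CuI (4 mol %), Et3N, DMF, rt → 70 °C, Ar
Reagents that add atoms: none
Why: Sonogashira coupling at the aryl iodide gives the o-alkynylphenol, whose phenol (acidified by the para formyl group) adds 5-endo-dig to the metal-activated alkyne in the same flask, a standard one-pot benzofuran annulation that tolerates the aldehyde.

**Step 2**
Reactants: 4 2-(4-methoxyphenyl)-1-benzofuran-5-carbaldehyde; 5 triethyl phosphonoacetate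
Product: 6 ethyl (E)-3-[2-(4-methoxyphenyl)-1-benzofuran-5-yl]prop-2-enoate
Conditions: LiCl, DBU, MeCN–THF, 0 °C → rt
Reagents that add atoms: none
Why: Horner–Wadsworth–Emmons olefination (Masamune–Roush conditions) of a non-enolisable aromatic aldehyde with a stabilised phosphonate should give the (E)-enoate.

**Step 3**
Reactants: 6 ethyl (E)-3-[2-(4-methoxyphenyl)-1-benzofuran-5-yl]prop-2-enoate
Product: 7 (E)-3-[2-(4-methoxyphenyl)-1-benzofuran-5-yl]prop-2-en-1-ol
Conditions: DIBAL-H (2.5 equiv), CH2Cl2, −78 → 0 °C; aq. Rochelle salt
Reagents that add atoms: none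
Why: 1,2-Reduction of an α,β-unsaturated ester with DIBAL-H is the standard route to (E)-cinnamyl-type alcohols and leaves the benzofuran and the aryl methyl ether untouched.

**Step 4**
Reactants: 7 (E)-3-[2-(4-methoxyphenyl)-1-benzofuran-5-yl]prop-2-en-1-ol
Product: 8 methyl (E)-3-[2-(4-methoxyphenyl)-1-benzofuran-5-yl]prop-2-en-1-yl carbonate
Conditions: ClCO2Me, pyridine, CH2Cl2, 0 °C → rt
Reagents that add atoms: methyl chloroformate, COC(=O)Cl
Why: O-Acylation of the primary allylic alcohol with a chloroformate installs a leaving group that, on ionisation and loss of CO2, supplies its own base (methoxide) for the next step.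

**Step 5**
Reactants: 8 methyl (E)-3-[2-(4-methoxyphenyl)-1-benzofuran-5-yl]prop-2-en-1-yl carbonate; 9 paeonol (2-hydroxy-4-methoxyacetophenone)
Product: 10 (S)-1-[4-methoxy-2-({1-[2-(4-methoxyphenyl)-1-benzofuran-5-yl]prop-2-en-1-yl}oxy)phenyl]ethan-1-one
Conditions: [Ir(cod)Cl]2 (2 mol %), (Sa,Sc,Sc)-L (4 mol %; L = (S)-BINOL-derived N,N-bis[(S)-1-phenylethyl]phosphoramidite), TBD (8 mol %), THF, rt (activation); then 8, 9 (1.5 equiv), THF, rt, Ar
Reagents that add atoms: none
Why: In this iridium-catalysed asymmetric allylic etherification the cyclometallated Ir–phosphoramidite ionises the linear carbonate to an (η3-allyl)iridium species, and the aryloxide (formed from 9 by the released methoxide) attacks the aryl-substituted terminus anti to the metal, so the branched ether forms and the ligand fixes the allyl face and hence (S)-C2.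

**Step 6**
Reactants: 10 (S)-1-[4-methoxy-2-({1-[2-(4-methoxyphenyl)-1-benzofuran-5-yl]prop-2-en-1-yl}oxy)phenyl]ethan-1-one
Product: 11 (S)-branched allyl aryl ether with an ortho 1-(tert-butyldimethylsilyloxy)vinyl group (TBS enol ether of 10)
Conditions: TBSOTf (1.3 equiv), Et3N (3 equiv), CH2Cl2, −20 → 0 °C; cold aq. NaHCO3; Et3N-deactivated silica
Reagents that add atoms: tert-butyldimethylsilyl triflate, CC(C)(C)[Si](C)(C)OS(=O)(=O)C(F)(F)F
Why: Soft enolisation (O-silylation of the aryl ketone followed by removal of a proton from its only α-position, the methyl group) gives the terminal silyl enol ether, and the excess amine present from the start keeps the medium free of acid so the allylic benzylic ether is not ionised.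

**Step 7**
Reactants: 11 (S)-branched allyl aryl ether with an ortho 1-(tert-butyldimethylsilyloxy)vinyl group
Product: 12 (S)-4-(tert-butyldimethylsilyloxy)-7-methoxy-2-[2-(4-methoxyphenyl)-1-benzofuran-5-yl]-2H-chromene
Conditions: Grubbs II (5 + 5 mol %), 1,4-benzoquinone (10 mol %), CH2Cl2 (5 mM), 40 °C, Ar sparge, dark; filtration through neutral alumina
Reagents that add atoms: none
Why: The ruthenium benzylidene exchanges first with the only monosubstituted alkene, the vinyl group on C2, and the new alkylidene adds in an intramolecular [2+2] fashion across the 1-silyloxyvinyl group on C4a; cycloreversion of the ruthenacyclobutane leaves the C3=C4 bond and a ruthenium methylidene that carries the chain, ethene being swept out. The closest known reaction type is silyl enol ether–ene ring-closing metathesis, which gives carbocyclic silyl enol ethers and benzo-fused 4-silyloxy-1,2-dihydroquinolines from nitrogen analogues of 11, together with the diene metathesis of o-vinylphenyl allyl ethers to 2H-chromenes. Ring C closes as a six-membered ring with an endocyclic double bond from a 1,7-diene in which C4, C4a, C8a and O1 are already held close to one plane by ring A, so few rotors have to be frozen. No stereocentre is created, and C2 is a spectator whose four bonds stay intact in a neutral medium free of phenoxide, enolate and acid. The step needs initiation at the vinyl group rather than at the enol ether, and closure rather than dimerisation: the first is secured by the steric and electronic reluctance of the 1,1-disubstituted oxygen-bearing alkene and by the aromatic character of the benzofuran C2=C3 bond, the second by the ortho tether and high dilution. Benzoquinone intercepts ruthenium hydrides that would shift the allylic double bond, 40 °C lies well below the onset of the aromatic Claisen rearrangement, and darkness blocks the photochemical 6π opening of the 2H-chromene that would scramble C2.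

**Step 8**
Reactants: 12 (S)-4-(tert-butyldimethylsilyloxy)-7-methoxy-2-[2-(4-methoxyphenyl)-1-benzofuran-5-yl]-2H-chromene
Product: 13 (S)-7-methoxy-2-[2-(4-methoxyphenyl)-1-benzofuran-5-yl]chroman-4-one
Conditions: aq. HCl (cat., 1 M), THF–H2O 9:1, 0 °C, dark
Reagents that add atoms: none
Why: Acid hydrolysis of a silyl enol ether runs through protonation at C3 and attack of water on silicon, so the ketone appears without an enolate stage and the retro-oxa-Michael opening that would racemise C2 is not available under cold dilute acid.

**Compound list**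
1 | 4-hydroxy-3-iodobenzaldehyde | O=Cc1ccc(O)c(I)c1 | starting material
2 | 4-ethynylanisole | C#Cc1ccc(OC)cc1 | starting material
3 | 4-hydroxy-3-[(4-methoxyphenyl)ethynyl]benzaldehyde | O=Cc1ccc(O)c(C#Cc2ccc(OC)cc2)c1 | intermediate (not isolated)
4 | 2-(4-methoxyphenyl)-1-benzofuran-5-carbaldehyde | COc1ccc(-c2cc3cc(C=O)ccc3o2)cc1 | intermediate
5 | triethyl phosphonoacetate | CCOC(=O)CP(=O)(OCC)OCC | starting material
6 | ethyl (E)-3-[2-(4-methoxyphenyl)-1-benzofuran-5-yl]prop-2-enoate | CCOC(=O)/C=C/c1ccc2oc(-c3ccc(OC)cc3)cc2c1 | intermediate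
7 | (E)-3-[2-(4-methoxyphenyl)-1-benzofuran-5-yl]prop-2-en-1-ol | OC/C=C/c1ccc2oc(-c3ccc(OC)cc3)cc2c1 | intermediate
8 | methyl (E)-3-[2-(4-methoxyphenyl)-1-benzofuran-5-yl]prop-2-en-1-yl carbonate | COC(=O)OC/C=C/c1ccc2oc(-c3ccc(OC)cc3)cc2c1 | intermediate
9 | paeonol (2-hydroxy-4-methoxyacetophenone) | CC(=O)c1ccc(OC)cc1O | starting material
10 | (S)-1-[4-methoxy-2-({1-[2-(4-methoxyphenyl)-1-benzofuran-5-yl]prop-2-en-1-yl}oxy)phenyl]ethan-1-one | COc1ccc(-c2cc3cc([C@@H](Oc4cc(OC)ccc4C(C)=O)C=C)ccc3o2)cc1 | intermediate
11 | (S)-5-[1-({2-[1-(tert-butyldimethylsilyloxy)vinyl]-5-methoxyphenyl}oxy)prop-2-en-1-yl]-2-(4-methoxyphenyl)-1-benzofuran | COc1ccc(-c2cc3cc([C@@H](Oc4cc(OC)ccc4C(=C)O[Si](C)(C)C(C)(C)C)C=C)ccc3o2)cc1 | intermediate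
12 | (S)-4-(tert-butyldimethylsilyloxy)-7-methoxy-2-[2-(4-methoxyphenyl)-1-benzofuran-5-yl]-2H-chromene | COc1ccc(-c2cc3cc([C@@H]4C=C(O[Si](C)(C)C(C)(C)C)c5ccc(OC)cc5O4)ccc3o2)cc1 | intermediate
13 | (S)-7-methoxy-2-[2-(4-methoxyphenyl)-1-benzofuran-5-yl]chroman-4-one | COc1ccc(-c2cc3cc([C@@H]4CC(=O)c5ccc(OC)cc5O4)ccc3o2)cc1 | target

Total step count: 8. Longest linear sequence: 8 steps (1 → 13); 9 enters at step 5.

**Steps most likely to fail**

**Step 7.**
- **Risk:** The hindered, electron-rich enol ether may engage slowly, and ruthenium may be trapped as an inert oxygen-stabilised carbene. Homodimerisation at the vinyl group or hydride-induced alkene migration could then take over.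
- **Fallback:** The ring is closed on a plain styrene and the C4 oxygen is introduced afterwards. The fallback sets out from 8 and comes back at 13.
- Wittig methylenation of commercial 2-hydroxy-4-methoxybenzaldehyde gives 5-methoxy-2-vinylphenol F1, which replaces 9 under the conditions of step 5 and gives the (S)-branched o-vinylphenyl ether F2.
- Ring-closing metathesis between its two monosubstituted alkenes gives the (S)-2-aryl-7-methoxy-2H-chromene F3.
- Mukaiyama hydration (Mn(dpm)3, PhSiH3, O2, i-PrOH, 0 °C) places the hydroxyl group on C4 through the benzylic radical and gives the (2S)-flavan-4-ol F4 as a mixture of C4 epimers.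
- Dess–Martin oxidation converts both epimers into 13.

**Step 5.**
- **Risk:** The hydrogen-bonded, weakly nucleophilic aryloxide may attack slowly. The product is the ether of a good leaving group on an electron-rich benzylic allylic carbon, so the catalyst may re-ionise it, which would erode the branched selectivity and the facial selectivity.
- **Fallback:** The stereocentre is made as a carbinol and the aryl–oxygen bond is formed instead, so the C2–O bond is never broken. The fallback sets out from 4 and comes back at 10.
- Vinylmagnesium bromide adds to 4 to give the racemic 1-arylprop-2-en-1-ol F5.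
- Lipase-catalysed kinetic resolution (CAL-B, vinyl acetate) should acylate the (R)-enantiomer. This leaves the (S)-1-arylprop-2-en-1-ol F6, which is separated from the (R)-acetate F7.
- The potassium alkoxide of F6 (KHMDS, THF–DMF, −20 °C → rt) displaces fluoride from commercial 2-fluoro-4-methoxyacetophenone (CC(=O)c1ccc(OC)cc1F) by nucleophilic aromatic substitution and gives 10 with retention at C2.

**Step 6.**
- **Risk:** The silyl triflate may ionise the C2–O1 bond, with loss of configuration or migration of the allyl group. The enol ether may also hydrolyse on isolation.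
- **Fallback:** The enol ether is made from an ester by carbonyl methylenation under non-acidic conditions. The fallback sets out from 8 and comes back at 13.
- Commercial methyl 2-hydroxy-4-methoxybenzoate replaces 9 under the conditions of step 5 and gives the (S)-branched aryloxy benzoate F8.
- Petasis methylenation (Cp2TiMe2, toluene, 70 °C, dark) gives the (S)-1-methoxyvinyl diene F9.
- Enol ether–ene ring-closing metathesis under the conditions of step 7 gives the (S)-4,7-dimethoxy-2-aryl-2H-chromene F10.
- Hydrolysis with cold dilute acid, as in step 8, releases 13.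

**Further compounds**
F1 | step 7 | 5-methoxy-2-vinylphenol | C=Cc1ccc(OC)cc1O
F2 | step 7 | (S)-5-{1-[(5-methoxy-2-vinylphenyl)oxy]prop-2-en-1-yl}-2-(4-methoxyphenyl)-1-benzofuran | COc1ccc(-c2cc3cc([C@@H](Oc4cc(OC)ccc4C=C)C=C)ccc3o2)cc1
F3 | step 7 | (S)-7-methoxy-2-[2-(4-methoxyphenyl)-1-benzofuran-5-yl]-2H-chromene | COc1ccc(-c2cc3cc([C@@H]4C=Cc5ccc(OC)cc5O4)ccc3o2)cc1
F4 | step 7 | (2S)-7-methoxy-2-[2-(4-methoxyphenyl)-1-benzofuran-5-yl]chroman-4-ol (C4 epimers) | COc1ccc(-c2cc3cc([C@@H]4CC(O)c5ccc(OC)cc5O4)ccc3o2)cc1
F5 | step 5 | rac-1-[2-(4-methoxyphenyl)-1-benzofuran-5-yl]prop-2-en-1-ol | COc1ccc(-c2cc3cc(C(O)C=C)ccc3o2)cc1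
F6 | step 5 | (S)-1-[2-(4-methoxyphenyl)-1-benzofuran-5-yl]prop-2-en-1-ol | COc1ccc(-c2cc3cc([C@@H](O)C=C)ccc3o2)cc1
F7 | step 5 | (R)-1-[2-(4-methoxyphenyl)-1-benzofuran-5-yl]prop-2-en-1-yl acetate | COc1ccc(-c2cc3cc([C@H](OC(C)=O)C=C)ccc3o2)cc1
F8 | step 6 | methyl (S)-4-methoxy-2-({1-[2-(4-methoxyphenyl)-1-benzofuran-5-yl]prop-2-en-1-yl}oxy)benzoate | COc1ccc(-c2cc3cc([C@@H](Oc4cc(OC)ccc4C(=O)OC)C=C)ccc3o2)cc1
F9 | step 6 | (S)-5-(1-{[5-methoxy-2-(1-methoxyvinyl)phenyl]oxy}prop-2-en-1-yl)-2-(4-methoxyphenyl)-1-benzofuran | COc1ccc(-c2cc3cc([C@@H](Oc4cc(OC)ccc4C(=C)OC)C=C)ccc3o2)cc1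
F10 | step 6 | (S)-4,7-dimethoxy-2-[2-(4-methoxyphenyl)-1-benzofuran-5-yl]-2H-chromene | COc1ccc(-c2cc3cc([C@@H]4C=C(OC)c5ccc(OC)cc5O4)ccc3o2)cc1
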